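**Plan**
The target is an achiral biflavone ether. Unit 1 (the flavone whose ring B carries the ether oxygen at C4') is joined to C8 of unit 2. Ring A of unit 1 bears oxygen on C5, C7 and C8a, the 1,3,5-pattern of a phloroglucinol that an acetate-type chain reaches by C-acylation, so this ring is made last.
Cuts, in retrosynthetic order: the O-methyl, peri O-methyl and O-benzyl adjustments; C4a–C5 of unit 1 (Claisen); the O1–C2 bond of ring C of unit 1 and the chain bond between the ynone carbonyl and the methyl terminus of methyl 3,5-dioxohexanoate; the alkyne; the diaryl ether bond; the C8–O bond of unit 2.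
Forward: apigenin becomes protected, 8-hydroxylated unit 2; 4-fluorobenzaldehyde is attached by SNAr; the aldehyde is grown into an alkynyl Weinreb amide; the chain is joined; ring C of unit 1 closes as a 4-pyranone; ring A closes; methylation and deprotection finish.
Stereochemistry: the target has no stereocentre and no stereogenic double bond, so nothing has to be set.

Key step: step 9

Remark: the 4-pyranone is numbered with the keto ester chain on C2 and the aryl group on C6, so the ring carbon that becomes C4a of unit 1 is pyranone C3; methyl 3,5-dioxohexanoate, the Ohira–Bestmann reagent and N-methoxy-N-methylcarbamoyl chloride are taken as purchased.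

**Route**

Step 1
Reactants: 1 apigenin
Product: 2 genkwanin (5,4'-dihydroxy-7-methoxyflavone)
Conditions: MeI (1.05 equiv), K2CO3 (1.05 equiv), DMF, 0 °C to rt
Reagents that add atoms: iodomethane, CI
Why: Williamson etherification in which the 7-hydroxyl, para to the ring carbonyl and the most acidic phenol of apigenin, should be alkylated first with one equivalent of base, while the 5-hydroxyl stays locked in its hydrogen bond to the carbonyl.

Step 2
Reactants: 2 genkwanin
Product: 3 4'-benzyloxy-5-hydroxy-7-methoxyflavone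
Conditions: BnBr (1.1 equiv), K2CO3, DMF, rt
Reagents that add atoms: benzyl bromide, BrCc1ccccc1
Why: Williamson etherification of the only free non-chelated phenol; the hydrogen-bonded 5-hydroxyl should not react under these mild conditions.

Step 3
Reactants: 3 4'-benzyloxy-5-hydroxy-7-methoxyflavone
Product: 5 4'-benzyloxy-5,8-dihydroxy-7-methoxyflavone, via potassium flavon-8-yl sulfate 4 (not isolated)
Conditions: K2S2O8, KOH, H2O/pyridine, 15–20 °C; then aq. HCl, trace Na2SO3, 80 °C
Reagents that add atoms: potassium peroxodisulfate, [K+].[K+].[O-]S(=O)(=O)OOS(=O)(=O)[O-]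
Why: Elbs persulfate oxidation, in which the 5-phenoxide is attacked by peroxodisulfate at its free para position C8 to give the aryl sulfate, which acid hydrolysis should convert into the 8-phenol, the established way of 8-hydroxylating 5-hydroxyflavones.

Step 4
Reactants: 5 4'-benzyloxy-5,8-dihydroxy-7-methoxyflavone; 6 4-fluorobenzaldehyde
Product: 7 4-[(4'-benzyloxy-5-hydroxy-7-methoxyflavon-8-yl)oxy]benzaldehyde
Conditions: K2CO3 (1.2 equiv), DMF, 90 °C, argon
Reagents that add atoms: none
Why: Nucleophilic aromatic substitution through a Meisenheimer adduct para to the formyl group, in which the free and more acidic 8-phenoxide should react in preference to the chelated 5-hydroxyl, as in the known selective 8-O-alkylation of 5,8-dihydroxyflavones.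

Step 5
Reactants: 7 4-[(4'-benzyloxy-5-hydroxy-7-methoxyflavon-8-yl)oxy]benzaldehyde
Product: 8 4-[(4'-benzyloxy-5,7-dimethoxyflavon-8-yl)oxy]benzaldehyde
Conditions: MeI (excess), K2CO3, DMF, 50 °C
Reagents that add atoms: iodomethane, CI
Why: Williamson etherification under forcing conditions, the standard way to methylate a chelated peri hydroxyl, here to keep that phenol out of the later acylation and strong-base steps.

Step 6
Reactants: 8 4-[(4'-benzyloxy-5,7-dimethoxyflavon-8-yl)oxy]benzaldehyde
Product: 9 4'-benzyloxy-8-(4-ethynylphenoxy)-5,7-dimethoxyflavone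
Conditions: dimethyl (1-diazo-2-oxopropyl)phosphonate, K2CO3, MeOH/THF, rt
Reagents that add atoms: dimethyl (1-diazo-2-oxopropyl)phosphonate, COP(=O)(OC)C(=[N+]=[N-])C(C)=O
Why: Seyferth–Gilbert homologation with the Ohira–Bestmann reagent, whose mild carbonate and methanol conditions should leave the flavone, the ethers and the benzyl group untouched.

Step 7
Reactants: 9 4'-benzyloxy-8-(4-ethynylphenoxy)-5,7-dimethoxyflavone
Product: 11 3-{4-[(4'-benzyloxy-5,7-dimethoxyflavon-8-yl)oxy]phenyl}-N-methoxy-N-methylprop-2-ynamide, via lithium acetylide 10 (not isolated)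
Conditions: LiN(SiMe3)2, THF, −78 to −40 °C; ClC(O)N(OMe)Me, −78 to 0 °C
Reagents that add atoms: N-methoxy-N-methylcarbamoyl chloride, CON(C)C(Cl)=O
Why: Acylation of a lithium acetylide with a carbamoyl chloride to give the alkynyl Weinreb amide, the non-nucleophilic silylamide base being chosen so that nothing adds to the chromone of unit 2.

Step 8
Reactants: 11 3-{4-[(4'-benzyloxy-5,7-dimethoxyflavon-8-yl)oxy]phenyl}-N-methoxy-N-methylprop-2-ynamide; 12 methyl 3,5-dioxohexanoate
Product: 15 methyl 4-(6-{4-[(4'-benzyloxy-5,7-dimethoxyflavon-8-yl)oxy]phenyl}-4-oxo-4H-pyran-2-yl)-3-oxobutanoate, via trilithium trianion of methyl 3,5-dioxohexanoate 13 (not isolated), via acyclic ynone triketo ester 14 (not isolated)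
Conditions: 12, LiN(i-Pr)2 (3 equiv per 12), THF, 0 °C; 11, −78 to −20 °C; cold 1 M HCl; then p-TsOH·H2O (cat.), CH2Cl2, rt
Reagents that add atoms: none
Why: Terminal acylation of a β-dicarbonyl polyanion by a Weinreb amide, whose chelated tetrahedral adduct should enforce 1,2-addition and stop at the ynone, followed by acid-catalysed 6-endo-dig oxa-Michael addition of the enol oxygen of the C5 carbonyl to the ynone, the usual closure of acetylenic β-diketones to 4-pyranones and the only oxygen that can reach the alkyne terminus through a six-membered ring.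

Step 9
Reactants: 15 methyl 4-(6-{4-[(4'-benzyloxy-5,7-dimethoxyflavon-8-yl)oxy]phenyl}-4-oxo-4H-pyran-2-yl)-3-oxobutanoate
Product: 16 4'-[(4'-benzyloxy-5,7-dimethoxyflavon-8-yl)oxy]-5,7-dihydroxyflavone
Conditions: Mg(OMe)2 (4 equiv), MeOH/THF, 60 °C; then 1 M HCl
Reagents that add atoms: none
Why: Proposed new method: Mg(OMe)2 should deprotonate the methylene between the pyranone and the ketone to give an extended dienolate whose charge is shared by that carbon, pyranone C3 and the pyranone carbonyl oxygen, held as a magnesium chelate that brings the ester within reach of C3. C3 then adds to the ester carbon, methoxide leaves, and the cyclohexenedione tautomerises to the 5,7-dihydroxy ring A, aromatisation and the chelated 5-hydroxyl making the closure irreversible. The closest known reaction type is the base-mediated biomimetic Claisen cyclisation of open-chain 3,5,7-triketo esters to acylphloroglucinols, here run with three carbonyl groups of the chain tied up in the 4-pyranone. Ring A closes in a 6-(enolexo)-exo-trig mode and no stereocentre is formed. The selectivity needed is C-acylation at pyranone C3 over aldol, lactone and ring-opening pathways: the pyranone removes the ketone electrophiles an aldol closure would need, C3 is the only nucleophilic carbon that reaches the ester through a six-membered transition state, and the weakly nucleophilic magnesium alkoxide should spare the pyranone and the flavone of unit 2.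

Step 10
Reactants: 16 4'-[(4'-benzyloxy-5,7-dimethoxyflavon-8-yl)oxy]-5,7-dihydroxyflavone
Product: 17 4'-[(4'-benzyloxy-5,7-dimethoxyflavon-8-yl)oxy]-5-hydroxy-7-methoxyflavone
Conditions: MeI (1.1 equiv), K2CO3 (1.1 equiv), acetone, rt
Reagents that add atoms: iodomethane, CI
Why: Williamson etherification of the acidic 7-hydroxyl of unit 1, the only phenol not held in a hydrogen bond to a carbonyl, so the 5-hydroxyl should stay free.

Step 11
Reactants: 17 4'-[(4'-benzyloxy-5,7-dimethoxyflavon-8-yl)oxy]-5-hydroxy-7-methoxyflavone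
Product: 18 4'-[(5,4'-dihydroxy-7-methoxyflavon-8-yl)oxy]-5-hydroxy-7-methoxyflavone (CNP0415865.0)
Conditions: BCl3 (excess), C6HMe5, CH2Cl2, −78 to 0 °C; MeOH, then aq. HCl
Reagents that add atoms: none
Why: Lewis acid ether cleavage in which BCl3, bound to the C4 carbonyl of unit 2, should remove only the peri 5-methyl group and, with pentamethylbenzene as benzyl cation scavenger, the benzyl ether, leaving both 7-methoxy groups and the diaryl ether intact.

**Compound list**
1 | apigenin (5,7,4'-trihydroxyflavone) | O=c1cc(-c2ccc(O)cc2)oc2cc(O)cc(O)c12 | starting material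
2 | genkwanin (5,4'-dihydroxy-7-methoxyflavone) | COc1cc(O)c2c(=O)cc(-c3ccc(O)cc3)oc2c1 | intermediate
3 | 4'-benzyloxy-5-hydroxy-7-methoxyflavone | COc1cc(O)c2c(=O)cc(-c3ccc(OCc4ccccc4)cc3)oc2c1 | intermediate
4 | potassium 4'-benzyloxy-5-hydroxy-7-methoxyflavon-8-yl sulfate (formed in the flask) | COc1cc(O)c2c(=O)cc(-c3ccc(OCc4ccccc4)cc3)oc2c1OS(=O)(=O)[O-].[K+] | intermediate
5 | 4'-benzyloxy-5,8-dihydroxy-7-methoxyflavone | COc1cc(O)c2c(=O)cc(-c3ccc(OCc4ccccc4)cc3)oc2c1O | intermediate
6 | 4-fluorobenzaldehyde | O=Cc1ccc(F)cc1 | starting material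
7 | 4-[(4'-benzyloxy-5-hydroxy-7-methoxyflavon-8-yl)oxy]benzaldehyde | O=Cc1ccc(Oc2c(OC)cc(O)c3c(=O)cc(-c4ccc(OCc5ccccc5)cc4)oc23)cc1 | intermediate
8 | 4-[(4'-benzyloxy-5,7-dimethoxyflavon-8-yl)oxy]benzaldehyde | O=Cc1ccc(Oc2c(OC)cc(OC)c3c(=O)cc(-c4ccc(OCc5ccccc5)cc4)oc23)cc1 | intermediate
9 | 4'-benzyloxy-8-(4-ethynylphenoxy)-5,7-dimethoxyflavone | C#Cc1ccc(Oc2c(OC)cc(OC)c3c(=O)cc(-c4ccc(OCc5ccccc5)cc4)oc23)cc1 | intermediate
10 | lithium acetylide of 9 (formed in the flask) | [Li+].[C-]#Cc1ccc(Oc2c(OC)cc(OC)c3c(=O)cc(-c4ccc(OCc5ccccc5)cc4)oc23)cc1 | intermediate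
11 | 3-{4-[(4'-benzyloxy-5,7-dimethoxyflavon-8-yl)oxy]phenyl}-N-methoxy-N-methylprop-2-ynamide | CON(C)C(=O)C#Cc1ccc(Oc2c(OC)cc(OC)c3c(=O)cc(-c4ccc(OCc5ccccc5)cc4)oc23)cc1 | intermediate
12 | methyl 3,5-dioxohexanoate | COC(=O)CC(=O)CC(C)=O | starting material
13 | trilithium trianion of methyl 3,5-dioxohexanoate (formed in the flask) | [Li+].[Li+].[Li+].COC(=O)[CH-]C(=O)[CH-]C(=O)[CH2-] | intermediate
14 | methyl 9-{4-[(4'-benzyloxy-5,7-dimethoxyflavon-8-yl)oxy]phenyl}-3,5,7-trioxonon-8-ynoate (formed in the flask) | COC(=O)CC(=O)CC(=O)CC(=O)C#Cc1ccc(Oc2c(OC)cc(OC)c3c(=O)cc(-c4ccc(OCc5ccccc5)cc4)oc23)cc1 | intermediate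
15 | methyl 4-(6-{4-[(4'-benzyloxy-5,7-dimethoxyflavon-8-yl)oxy]phenyl}-4-oxo-4H-pyran-2-yl)-3-oxobutanoate | COC(=O)CC(=O)Cc1cc(=O)cc(-c2ccc(Oc3c(OC)cc(OC)c4c(=O)cc(-c5ccc(OCc6ccccc6)cc5)oc34)cc2)o1 | intermediate
16 | 4'-[(4'-benzyloxy-5,7-dimethoxyflavon-8-yl)oxy]-5,7-dihydroxyflavone | Oc1cc(O)c2c(=O)cc(-c3ccc(Oc4c(OC)cc(OC)c5c(=O)cc(-c6ccc(OCc7ccccc7)cc6)oc45)cc3)oc2c1 | intermediate
17 | 4'-[(4'-benzyloxy-5,7-dimethoxyflavon-8-yl)oxy]-5-hydroxy-7-methoxyflavone | COc1cc(O)c2c(=O)cc(-c3ccc(Oc4c(OC)cc(OC)c5c(=O)cc(-c6ccc(OCc7ccccc7)cc6)oc45)cc3)oc2c1 | intermediate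
18 | 4'-[(5,4'-dihydroxy-7-methoxyflavon-8-yl)oxy]-5-hydroxy-7-methoxyflavone (CNP0415865.0) | COc1cc(O)c2c(=O)cc(-c3ccc(Oc4c(OC)cc(O)c5c(=O)cc(-c6ccc(O)cc6)oc45)cc3)oc2c1 | target

**Step count and risks**
Total: 11 steps. Longest linear sequence: 11 steps, from apigenin 1 to the target 18; 4-fluorobenzaldehyde 6 and methyl 3,5-dioxohexanoate 12 enter as purchased.

Step 9 (key step, new method). The ester may sit as an unreactive magnesium enolate so that C-acylation at pyranone C3 stalls, while methoxide-induced retro-Claisen cleavage of the keto ester or opening of the pyranone drains material. The fallback builds unit 1 by known chalcone chemistry. It sets out from aldehyde 8: Claisen–Schmidt condensation with purchased 2'-hydroxy-4',6'-dimethoxyacetophenone (KOH, EtOH/THF, rt) should give the (E)-2'-hydroxychalcone F1. Oxidative cyclisation with catalytic I2 in DMSO at 130 °C should then give the biflavone tetramethyl benzyl ether F2. BCl3 with pentamethylbenzene should remove both peri methyl groups and the benzyl group, so the route is rejoined at the target 18.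

Step 8. The polyanion may be acylated incompletely or add in conjugate fashion to the ynamide, and the unprotected tetracarbonyl chain may undergo aldol or lactone closure before the pyranone has formed. The fallback masks the keto ester end as a dioxinone. It sets out from Weinreb amide 11. The keto-dioxinone 2,2-dimethyl-6-(2-oxopropyl)-4H-1,3-dioxin-4-one F3 is made from purchased 2,2,6-trimethyl-4H-1,3-dioxin-4-one (LiN(SiMe3)2, then acetyl chloride). F3 is doubly deprotonated with LiN(i-Pr)2 and acylated at its methyl terminus by 11 to give the ynone diketo-dioxinone F4. Acid-catalysed 6-endo-dig closure (p-TsOH, CH2Cl2) should give the pyranonylmethyl dioxinone F5. Heating F5 in toluene with methanol at 110 °C should expel acetone, and the acylketene F6 so formed is trapped by methanol, rejoining the route at keto ester 15.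

Step 3. Conversion in the persulfate oxidation may be low, the hydroquinone may be over-oxidised to the 5,8-quinone, and the benzyl ether may be partly lost during acid hydrolysis of the sulfate. The fallback reverses the roles of the ether partners and replaces steps 3 to 5. It sets out from 3: methylation of the chelated hydroxyl (MeI, K2CO3, DMF, 50 °C) should give 4'-benzyloxy-5,7-dimethoxyflavone F7. Electrophilic iodination with N-iodosuccinimide in DMF should occur at C8, the most activated position of the 5,7-dimethoxy ring A, to give the 8-iodoflavone F8. Ullmann ether coupling of F8 with 4-hydroxybenzaldehyde (CuI, N,N-dimethylglycine, Cs2CO3, dioxane, 100 °C) should then rejoin the route at aldehyde 8.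

**Further compounds**
F1 | step 9 | (E)-3-{4-[(4'-benzyloxy-5,7-dimethoxyflavon-8-yl)oxy]phenyl}-1-(2-hydroxy-4,6-dimethoxyphenyl)prop-2-en-1-one | COc1cc(O)c(C(=O)/C=C/c2ccc(Oc3c(OC)cc(OC)c4c(=O)cc(-c5ccc(OCc6ccccc6)cc5)oc34)cc2)c(OC)c1
F2 | step 9 | 4'-[(4'-benzyloxy-5,7-dimethoxyflavon-8-yl)oxy]-5,7-dimethoxyflavone | COc1cc(OC)c2c(=O)cc(-c3ccc(Oc4c(OC)cc(OC)c5c(=O)cc(-c6ccc(OCc7ccccc7)cc6)oc45)cc3)oc2c1
F3 | step 8 | 2,2-dimethyl-6-(2-oxopropyl)-4H-1,3-dioxin-4-one | CC(=O)CC1=CC(=O)OC(C)(C)O1
F4 | step 8 | 6-(6-{4-[(4'-benzyloxy-5,7-dimethoxyflavon-8-yl)oxy]phenyl}-2,4-dioxohex-5-yn-1-yl)-2,2-dimethyl-4H-1,3-dioxin-4-one | CC1(C)OC(=O)C=C(CC(=O)CC(=O)C#Cc2ccc(Oc3c(OC)cc(OC)c4c(=O)cc(-c5ccc(OCc6ccccc6)cc5)oc34)cc2)O1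
F5 | step 8 | 6-[(6-{4-[(4'-benzyloxy-5,7-dimethoxyflavon-8-yl)oxy]phenyl}-4-oxo-4H-pyran-2-yl)methyl]-2,2-dimethyl-4H-1,3-dioxin-4-one | CC1(C)OC(=O)C=C(Cc2cc(=O)cc(-c3ccc(Oc4c(OC)cc(OC)c5c(=O)cc(-c6ccc(OCc7ccccc7)cc6)oc45)cc3)o2)O1
F6 | step 8 | 4-(6-{4-[(4'-benzyloxy-5,7-dimethoxyflavon-8-yl)oxy]phenyl}-4-oxo-4H-pyran-2-yl)-3-oxobut-1-en-1-one (acylketene) | O=C=CC(=O)Cc1cc(=O)cc(-c2ccc(Oc3c(OC)cc(OC)c4c(=O)cc(-c5ccc(OCc6ccccc6)cc5)oc34)cc2)o1
F7 | step 3 | 4'-benzyloxy-5,7-dimethoxyflavone | COc1cc(OC)c2c(=O)cc(-c3ccc(OCc4ccccc4)cc3)oc2c1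
F8 | step 3 | 4'-benzyloxy-8-iodo-5,7-dimethoxyflavone | COc1cc(OC)c2c(=O)cc(-c3ccc(OCc4ccccc4)cc3)oc2c1I
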